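## Retrosynthetic overview
1. Aryl C–C(=O) bond (ring A C-1 to the ketone): light-driven para acyl shift of the isomeric aryl ester, so the last step is a pure isomerisation.
2. Ester C(=O)–OAr bond: 5-methoxy-2-prenylphenol plus (S)-3-(4-hydroxyphenyl)lactic acid, joined under transient silyl cover.
3. C–O bond at the stereocentre: taken from the C–N bond of L-tyrosine with retention, so the only stereocentre is bought.
4. Ring A C-5–prenyl bond: ortho C-alkylation of 3-methoxyphenol. The prenyl group later blocks one ortho site during the acyl shift.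
5. Ring order: no ring is formed. Rings A and B are bought intact as 3-methoxyphenol and L-tyrosine.

Assumption: the SMILES descriptor reads as (S) at the carbinol carbon (OH > C=O > CH2Ar > H), the same spatial arrangement as in L-tyrosine, and this enantiomer is made.

## Route

**Step 1**
Reactants: 1 L-tyrosine
Product: 4 (S)-2-hydroxy-3-(4-hydroxyphenyl)propanoic acid, via diazonium carboxylate 2 (not isolated), via (R)-alpha-lactone 3 (not isolated)
Conditions: NaNO2 (1.5 equiv, slow addition), 1 M aq. H2SO4, 0 °C → rt, 16 h; EtOAc extraction, recrystallisation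
Reagents that add atoms: water, O
Why: Diazotisation of the α-amino acid with double inversion: the carboxylate expels N2 from 2 to give α-lactone 3, and water opens 3 at the same carbon, so C–O replaces C–N with net retention and the (S)-centre of L-tyrosine is carried over.

**Step 2**
Reactants: 5 3-methoxyphenol; 6 prenyl bromide (1-bromo-3-methylbut-2-ene)
Product: 8 5-methoxy-2-(3-methylbut-2-en-1-yl)phenol, via sodium 3-methoxyphenoxide 7 (not isolated)
Conditions: NaH (1.05 equiv), toluene, 0 °C → rt; then 6 (1.0 equiv), rt, 16 h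
Reagents that add atoms: none
Why: Ortho C-alkylation of a tight sodium phenoxide ion pair in a non-polar solvent (SN2 at the primary allylic bromide), in which the open C-6 beats C-2 that lies between the two oxygens; no stereocentre is formed.

**Step 3**
Reactants: 4 (S)-2-hydroxy-3-(4-hydroxyphenyl)propanoic acid; 8 5-methoxy-2-(3-methylbut-2-en-1-yl)phenol
Product: 12 5-methoxy-2-(3-methylbut-2-en-1-yl)phenyl (S)-2-hydroxy-3-(4-hydroxyphenyl)propanoate, via tris-TMS derivative 9 (not isolated), via bis-TMS acid chloride 10 (not isolated), via bis-TMS aryl ester 11 (not isolated)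
Conditions: TMSCl (3.3 equiv), pyridine (6 equiv), CH2Cl2, rt, 3 h; (COCl)2 (1.0 equiv), cat. DMF, 0 °C, 1 h; 8 (0.95 equiv), 0 °C → rt, 4 h; then 1 M aq. citric acid/THF, 0 °C → rt, 30 min
Reagents that add atoms: none
Why: Transient persilylation lets only the silyl ester be converted by the Vilsmeier reagent into acid chloride 10, pyridine-mediated O-acylation of phenol 8 (Einhorn-type acylation) gives 11, and mild aqueous acid strips both TMS ethers, while the weak base and low temperature avoid ketene formation so the stereocentre is untouched.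

**Step 4**
Reactants: 12 5-methoxy-2-(3-methylbut-2-en-1-yl)phenyl (S)-2-hydroxy-3-(4-hydroxyphenyl)propanoate
Product: 15 Lespeflorin C3, via acyl/aryloxyl radical pair 13 (not isolated), via 4-acylcyclohexa-2,5-dienone 14 (not isolated)
Conditions: hν (254 nm, low-pressure mercury lamp, FEP flow coil), degassed MeCN (5 mM) with 1 vol% AcOH, 0 °C, ca. 15 min residence time, ca. 70% conversion, recovered 12 recycled
Reagents that add atoms: none
Why: Proposed new method: a protecting-group-free, stereoretentive para-photo-Fries (formal 1,5-acyl shift) of an enantiopure α-hydroxyacyl aryl ester, a substrate class (free α-OH stereocentre on the migrating acyl, free phenol, prenyl alkene) on which it has not been shown; singlet excitation homolyses the ArO–C(=O) bond to the caged pair 13, whose σ-acyl radical leaves the neighbouring stereocentre untouched and recombines (about 10^9 to 10^10 s-1) at least a hundred times faster than it loses CO, and because one ortho carbon carries the prenyl group and the other is squeezed between two oxygen substituents, bonding goes mainly to the high-spin para carbon to give dienone 14, which AcOH tautomerises to 15 before it absorbs further light; closest known reaction type: photo-Fries rearrangement of ortho-blocked aryl acetates and benzoates to para-hydroxyaryl ketones.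

## Compound list
1 | L-tyrosine, (S)-2-amino-3-(4-hydroxyphenyl)propanoic acid | N[C@@H](Cc1ccc(O)cc1)C(=O)O | starting material
2 | (S)-2-diazonio-3-(4-hydroxyphenyl)propanoate (diazonium carboxylate) | [O-]C(=O)[C@@H]([N+]#N)Cc1ccc(O)cc1 | intermediate
3 | (R)-3-(4-hydroxybenzyl)oxiran-2-one (α-lactone) | O=C1[C@H](O1)Cc2ccc(O)cc2 | intermediate
4 | (S)-2-hydroxy-3-(4-hydroxyphenyl)propanoic acid | OC(=O)[C@@H](O)Cc1ccc(O)cc1 | intermediate
5 | 3-methoxyphenol | COc1cccc(O)c1 | starting material
6 | prenyl bromide, 1-bromo-3-methylbut-2-ene | CC(C)=CCBr | starting material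
7 | sodium 3-methoxyphenoxide | [Na+].[O-]c1cccc(OC)c1 | intermediate
8 | 5-methoxy-2-(3-methylbut-2-en-1-yl)phenol | COc1ccc(CC=C(C)C)c(O)c1 | intermediate
9 | trimethylsilyl (S)-2-(trimethylsilyloxy)-3-[4-(trimethylsilyloxy)phenyl]propanoate | C[Si](C)(C)OC(=O)[C@@H](O[Si](C)(C)C)Cc1ccc(O[Si](C)(C)C)cc1 | intermediate
10 | (S)-2-(trimethylsilyloxy)-3-[4-(trimethylsilyloxy)phenyl]propanoyl chloride | ClC(=O)[C@@H](O[Si](C)(C)C)Cc1ccc(O[Si](C)(C)C)cc1 | intermediate
11 | 5-methoxy-2-(3-methylbut-2-en-1-yl)phenyl (S)-2-(trimethylsilyloxy)-3-[4-(trimethylsilyloxy)phenyl]propanoate | COc1ccc(CC=C(C)C)c(OC(=O)[C@@H](O[Si](C)(C)C)Cc2ccc(O[Si](C)(C)C)cc2)c1 | intermediate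
12 | 5-methoxy-2-(3-methylbut-2-en-1-yl)phenyl (S)-2-hydroxy-3-(4-hydroxyphenyl)propanoate | COc1ccc(CC=C(C)C)c(OC(=O)[C@@H](O)Cc2ccc(O)cc2)c1 | intermediate
13 | caged pair of the 5-methoxy-2-prenylphenoxyl radical and the (S)-2-hydroxy-3-(4-hydroxyphenyl)propanoyl radical | COc1ccc(CC=C(C)C)c([O])c1.O=[C][C@@H](O)Cc1ccc(O)cc1 | intermediate
14 | 4-[(S)-2-hydroxy-3-(4-hydroxyphenyl)propanoyl]-5-methoxy-2-(3-methylbut-2-en-1-yl)cyclohexa-2,5-dien-1-one (both epimers at the ring sp3 carbon) | COC1=CC(=O)C(CC=C(C)C)=CC1C(=O)[C@@H](O)Cc2ccc(O)cc2 | intermediate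
15 | Lespeflorin C3, (S)-2-hydroxy-1-[4-hydroxy-2-methoxy-5-(3-methylbut-2-en-1-yl)phenyl]-3-(4-hydroxyphenyl)propan-1-one | COc1cc(O)c(CC=C(C)C)cc1C(=O)[C@@H](O)Cc1ccc(O)cc1 | target

## Step count and risks
Total steps: 4. Longest linear sequence: 3 (1 → 4 → 12 → 15).

**Risk 1, step 4 (the new step).**
- Some acyl shift may go to the remaining ortho carbon. That isomer is chelated, less polar and separable.
- Cage escape returns phenol 8, which goes back into step 3.
- The acyl radical may lose CO.
- Secondary photolysis of 15 is possible: Norrish-type α-cleavage, which could also erode ee, or photocyclisation of the ortho-prenylphenol to a chroman.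
- A realistic estimate is 40–50% of 15 based on recovered 12.

Fallback, all known chemistry; it sets out from 4 and comes back at 15. Compound 4 is coupled with N,O-dimethylhydroxylamine hydrochloride (EDC·HCl, HOBt, N-methylmorpholine, CH2Cl2/DMF) to the Weinreb amide (S)-2-hydroxy-3-(4-hydroxyphenyl)-N-methoxy-N-methylpropanamide F1. Both hydroxyls are then silylated (TBSCl, imidazole, DMF) to the bis-TBS Weinreb amide F2. In parallel, commercial 4-bromo-3-methoxyphenol F3 is ortho-C-prenylated with 6 (NaH, toluene, as in step 2) to 4-bromo-5-methoxy-2-(3-methylbut-2-en-1-yl)phenol F4. This is silylated (TBSCl, imidazole) to its TBS ether F5 and exchanged with n-BuLi (THF, −78 °C) to the aryllithium F6. F6 adds to F2 at −78 °C (Weinreb ketone synthesis, no over-addition, no epimerisation) to give the tris-TBS ether of Lespeflorin C3 F7. TBAF buffered with AcOH (THF, 0 °C) then gives 15.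

**Risk 2, step 2.**
- Competing O-prenylation.
- The C-2 regioisomer.
- Double alkylation, which keeps the yield near 40–50%.

Fallback; it sets out from 5 and comes back at 8. Compound 5 is O-alkylated with 3-chloro-3-methylbut-1-yne (DBU, cat. CuCl2, MeCN, 0 °C) to 1-methoxy-3-[(2-methylbut-3-yn-2-yl)oxy]benzene F8. The alkyne is semihydrogenated (H2, Pd/CaCO3 poisoned with Pb(OAc)2, quinoline, EtOAc) to 1-methoxy-3-[(2-methylbut-3-en-2-yl)oxy]benzene F9. An aromatic Claisen rearrangement (N,N-diethylaniline, 150 °C) then delivers the prenyl group to the less hindered ortho carbon and gives 8. The C–C bond is thus made by a [3,3] shift rather than by phenoxide alkylation.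

**Risk 3, step 3.**
- Partial racemisation through a ketene from 10.
- Oligoesters if the phenolic TMS ether falls off early.
- Loss of the activated aryl ester during desilylation.

Fallback; it sets out from 4 and comes back at 12. Compound 4 is persilylated (TBSCl, imidazole, DMF) to tert-butyldimethylsilyl (S)-2-(tert-butyldimethylsilyloxy)-3-[4-(tert-butyldimethylsilyloxy)phenyl]propanoate F10. The silyl ester alone is hydrolysed (AcOH/THF/H2O, rt) to (S)-2-(tert-butyldimethylsilyloxy)-3-[4-(tert-butyldimethylsilyloxy)phenyl]propanoic acid F11. A Steglich esterification with 8 (EDC·HCl, cat. DMAP, CH2Cl2, 0 °C) gives the isolable bis-TBS aryl ester F12. Et3N·3HF (MeCN, rt) then frees both hydroxyls to give 12. Here the acid chloride is replaced by a carbodiimide coupling of a purified, robustly protected acid.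

## Further compounds
F1 | step 4 | (S)-2-hydroxy-3-(4-hydroxyphenyl)-N-methoxy-N-methylpropanamide | CON(C)C(=O)[C@@H](O)Cc1ccc(O)cc1
F2 | step 4 | (S)-2-(tert-butyldimethylsilyloxy)-3-[4-(tert-butyldimethylsilyloxy)phenyl]-N-methoxy-N-methylpropanamide | CON(C)C(=O)[C@@H](O[Si](C)(C)C(C)(C)C)Cc1ccc(O[Si](C)(C)C(C)(C)C)cc1
F3 | step 4 | 4-bromo-3-methoxyphenol (bought) | COc1cc(O)ccc1Br
F4 | step 4 | 4-bromo-5-methoxy-2-(3-methylbut-2-en-1-yl)phenol | COc1cc(O)c(CC=C(C)C)cc1Br
F5 | step 4 | [4-bromo-5-methoxy-2-(3-methylbut-2-en-1-yl)phenoxy](tert-butyl)dimethylsilane | COc1cc(O[Si](C)(C)C(C)(C)C)c(CC=C(C)C)cc1Br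
F6 | step 4 | [4-(tert-butyldimethylsilyloxy)-2-methoxy-5-(3-methylbut-2-en-1-yl)phenyl]lithium | COc1cc(O[Si](C)(C)C(C)(C)C)c(CC=C(C)C)cc1[Li]
F7 | step 4 | (S)-2-(tert-butyldimethylsilyloxy)-1-[4-(tert-butyldimethylsilyloxy)-2-methoxy-5-(3-methylbut-2-en-1-yl)phenyl]-3-[4-(tert-butyldimethylsilyloxy)phenyl]propan-1-one | COc1cc(O[Si](C)(C)C(C)(C)C)c(CC=C(C)C)cc1C(=O)[C@@H](O[Si](C)(C)C(C)(C)C)Cc1ccc(O[Si](C)(C)C(C)(C)C)cc1
F8 | step 2 | 1-methoxy-3-[(2-methylbut-3-yn-2-yl)oxy]benzene | COc1cccc(OC(C)(C)C#C)c1
F9 | step 2 | 1-methoxy-3-[(2-methylbut-3-en-2-yl)oxy]benzene | COc1cccc(OC(C)(C)C=C)c1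
F10 | step 3 | tert-butyldimethylsilyl (S)-2-(tert-butyldimethylsilyloxy)-3-[4-(tert-butyldimethylsilyloxy)phenyl]propanoate | CC(C)(C)[Si](C)(C)OC(=O)[C@@H](O[Si](C)(C)C(C)(C)C)Cc1ccc(O[Si](C)(C)C(C)(C)C)cc1
F11 | step 3 | (S)-2-(tert-butyldimethylsilyloxy)-3-[4-(tert-butyldimethylsilyloxy)phenyl]propanoic acid | OC(=O)[C@@H](O[Si](C)(C)C(C)(C)C)Cc1ccc(O[Si](C)(C)C(C)(C)C)cc1
F12 | step 3 | 5-methoxy-2-(3-methylbut-2-en-1-yl)phenyl (S)-2-(tert-butyldimethylsilyloxy)-3-[4-(tert-butyldimethylsilyloxy)phenyl]propanoate | COc1ccc(CC=C(C)C)c(OC(=O)[C@@H](O[Si](C)(C)C(C)(C)C)Cc2ccc(O[Si](C)(C)C(C)(C)C)cc2)c1
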